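**Retrosynthetic overview**
1. Ring A piece: 2,4-dihydroxyacetophenone 1 + prenyl bromide 2 <= ketone 3 (aromatic C-prenylation at C3).
2. Ring B side chain: 4-hydroxyisophthalaldehyde 4 + 2-methylprop-1-enylmagnesium bromide 5 (through chelated phenolate 6) <= racemic 1-hydroxyprenyl phenol 7.
3. Key disconnection, O1–C2 of the dihydrofuran: 7 <= threo epoxy alcohol 8 <= trans-(2R,3R) dihydrobenzofuran aldehyde 9. Side-chain epoxidation and phenolate 5-exo opening follow the presumed biosynthesis, and both stereocentres are fixed in this one flask.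
4. Enone C=C, made last: 3 + 9 <= aldol 10 <= paratocarpin G 11 (Claisen–Schmidt, no protecting groups).
5. Ring order: both benzene rings are bought; the dihydrofuran is the only ring formed (step 3).

Assumption: the SMILES is read as (2R,3R), which is trans, with an E enone; 4, the THF solution of 5 and the L-fructose-derived Shi ketone are taken as catalogue items.

**Step 1**
Reactants: 1 2,4-dihydroxyacetophenone; 2 prenyl bromide (1-bromo-3-methylbut-2-ene)
Product: 3 1-[2,4-dihydroxy-3-(3-methylbut-2-en-1-yl)phenyl]ethan-1-one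
Conditions: KOH (1.1 equiv), H2O, 0 °C to rt, 16 h; chromatography (about 30% expected, 1 recovered)
Reagents that add atoms: prenyl bromide 2, CC(C)=CCBr
Why: Aromatic C-prenylation of an ambident phenolate (Friedel–Crafts-type alkylation): in water the phenolate oxygens are hydrogen-bonded, so the soft allylic bromide is attacked by carbon, and C3, ortho to both oxygens, is the most nucleophilic ring position; no stereocentre is formed.

**Step 2**
Reactants: 4 4-hydroxyisophthalaldehyde; 5 2-methylprop-1-enylmagnesium bromide (0.5 M in THF)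
Product: 7 racemic 4-hydroxy-3-(1-hydroxy-3-methylbut-2-en-1-yl)benzaldehyde, via bromomagnesium phenolate 6 (not isolated)
Conditions: 5 (2.05 equiv, slow addition), THF, −78 to −30 °C, 2 h; cold sat. aq NH4Cl; silica gel pretreated with Et3N
Reagents that add atoms: 2-methylprop-1-enylmagnesium bromide 5, CC(C)=C[Mg]Br
Why: Grignard 1,2-addition under chelation control: the first equivalent of 5 makes 6, whose divalent magnesium bridges the phenolate oxygen and the ortho formyl oxygen, so this carbonyl is Lewis-acid activated and receives the second equivalent from within the aggregate, while the para formyl group is only a deactivated vinylogous carboxylate; the carbinol centre is formed racemic on purpose.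

**Step 3**
Reactants: 7 racemic 4-hydroxy-3-(1-hydroxy-3-methylbut-2-en-1-yl)benzaldehyde (only its (S)-enantiomer is consumed)
Product: 9 (2R,3R)-3-hydroxy-2-(2-hydroxypropan-2-yl)-2,3-dihydro-1-benzofuran-5-carbaldehyde, via threo epoxy alcohol 8 (not isolated)
Conditions: L-fructose-derived Shi ketone, 1,2:4,5-di-O-isopropylidene-β-L-erythro-hexo-2,3-diulo-2,6-pyranose (C12H18O6, 30 mol %), 2KHSO5·KHSO4·K2SO4 and K2CO3 added side by side over 2 h to about 45% conversion (HPLC), Bu4NHSO4 (5 mol %), MeCN–CH2(OMe)2–aq Na2B4O7 buffer (pH 10.5), −5 °C; then 23 °C, 3 h; extract at pH 10.5 (unreacted 7 stays in the water as phenolate); chromatography, one recrystallisation (about 35%, about 90% ee before and >98% ee after crystallisation expected)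
Reagents that add atoms: potassium peroxymonosulfate KHSO5, [K+].[O-]S(=O)(=O)OO
Why: Proposed new method: a Shi asymmetric epoxidation run as a kinetic resolution and telescoped with a phenolate 5-exo-tet epoxide opening, the closest known reactions being the Shi epoxidation–cyclisation of ortho-prenylphenols, the chiral-dioxirane kinetic resolution of racemic olefins and the base-induced closure of ortho-hydroxyaryl epoxy carbinols; A1,3 strain with the cis methyl group holds the carbinol C–H of 7 in the alkene plane, so one alkene face carries OH and the other the aryl ring, and the L-series dioxirane, which delivers oxygen to the face that makes the (S)-epoxide carbon, meets the open OH face only in (S)-7 (matched, fast) and the aryl-shielded face in (R)-7 (mismatched, left behind), which fixes C3 as R by selection; the aryl ring of 8 then lies anti to the C2–O bond, so the phenolate attacks the less substituted epoxide carbon from the back, inverts it from S to R and gives the trans (2R,3R) ring.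

**Step 4**
Reactants: 3 1-[2,4-dihydroxy-3-(3-methylbut-2-en-1-yl)phenyl]ethan-1-one; 9 (2R,3R)-3-hydroxy-2-(2-hydroxypropan-2-yl)-2,3-dihydro-1-benzofuran-5-carbaldehyde
Product: 11 paratocarpin G, via aldol adduct 10 (not isolated)
Conditions: KOH (50% aq, 12 equiv), EtOH, 0 °C to rt, 48 h, Ar; ice, AcOH to pH 6
Reagents that add atoms: none
Why: Claisen–Schmidt condensation (aldol addition, then E1cB loss of water): the non-enolisable, non-phenolic aldehyde 9 is a good acceptor for the enolate of unprotected 3, elimination gives the conjugated, chelated E-enone under thermodynamic control, and C2 and C3 are untouched because neither C–H is acidic and the pH 6 work-up avoids ionising the benzylic alcohol.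

**Compound list**
1 | 2,4-dihydroxyacetophenone | CC(=O)c1ccc(O)cc1O | starting material
2 | prenyl bromide (1-bromo-3-methylbut-2-ene) | CC(C)=CCBr | starting material
3 | 1-[2,4-dihydroxy-3-(3-methylbut-2-en-1-yl)phenyl]ethan-1-one | CC(=O)c1ccc(O)c(CC=C(C)C)c1O | intermediate
4 | 4-hydroxyisophthalaldehyde (4-hydroxybenzene-1,3-dicarbaldehyde) | O=Cc1ccc(O)c(C=O)c1 | starting material
5 | 2-methylprop-1-enylmagnesium bromide | CC(C)=C[Mg]Br | starting material
6 | bromomagnesium 2,4-diformylphenolate (not isolated) | O=Cc1ccc(O[Mg]Br)c(C=O)c1 | intermediate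
7 | racemic 4-hydroxy-3-(1-hydroxy-3-methylbut-2-en-1-yl)benzaldehyde | O=Cc1ccc(O)c(c1)C(O)C=C(C)C | intermediate
8 | 3-{(R)-[(2S)-3,3-dimethyloxiran-2-yl](hydroxy)methyl}-4-hydroxybenzaldehyde, threo (not isolated) | O=Cc1ccc(O)c(c1)[C@@H](O)[C@@H]1OC1(C)C | intermediate
9 | (2R,3R)-3-hydroxy-2-(2-hydroxypropan-2-yl)-2,3-dihydro-1-benzofuran-5-carbaldehyde, trans | O=Cc1ccc2c(c1)[C@@H](O)[C@H](C(C)(C)O)O2 | intermediate
10 | 1-[2,4-dihydroxy-3-(3-methylbut-2-en-1-yl)phenyl]-3-hydroxy-3-[(2R,3R)-3-hydroxy-2-(2-hydroxypropan-2-yl)-2,3-dihydro-1-benzofuran-5-yl]propan-1-one, both carbinol epimers (not isolated) | CC(C)=CCc1c(O)ccc(C(=O)CC(O)c2ccc3c(c2)[C@@H](O)[C@H](C(C)(C)O)O3)c1O | intermediate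
11 | paratocarpin G, (E)-1-[2,4-dihydroxy-3-(3-methylbut-2-en-1-yl)phenyl]-3-[(2R,3R)-3-hydroxy-2-(2-hydroxypropan-2-yl)-2,3-dihydro-1-benzofuran-5-yl]prop-2-en-1-one | CC(C)=CCc1c(O)ccc(C(=O)/C=C/c2ccc3c(c2)[C@@H](O)[C@H](C(C)(C)O)O3)c1O | target

**Step count and risks**

Total step count: 4. Longest linear sequence: 3 (4 to 7 to 9 to 11).

Steps most likely to fail:

- **Step 3 (highest risk).** The resolution factor may be too small, so that the ee of 9 drops beyond 45% conversion. KHSO5 may also attack the formyl group (Dakin-type) or the phenolate.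
 - Fallback, from 7 back to 9: separate the two tasks.
 - VO(acac)2 (2 mol %) and t-BuOOH in CH2Cl2 at 0 °C epoxidise both enantiomers of 7 under hydroxyl direction and A1,3 control to the racemic threo epoxy alcohol F1.
 - K2CO3 in MeOH closes it to the racemic trans diol aldehyde F2.
 - An acylative kinetic resolution follows, with (R)-benzotetramisole ((R)-2-phenyl-2,3-dihydroimidazo[2,1-b][1,3]benzothiazole, C15H12N2S, 4 mol %), (i-PrCO)2O and i-Pr2NEt in CHCl3 at 0 °C. Taken to about 55% conversion, it turns the (3S) alcohol into the (2S,3S) isobutyrate F3, and unreacted 9 is recovered in >98% ee.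

- **Step 2.** The para formyl group may compete, giving the regioisomer or the bis-adduct. Also, 7 can lose water to the chromene on acidic contact.
 - Fallback, from 5 back to 9: take the second formyl group away.
 - 5 (2.05 equiv) is added to 5-bromosalicylaldehyde F4 to give the racemic bromo allylic alcohol F5.
 - The conditions of step 3 convert its (S)-enantiomer through the bromo epoxy alcohol F6 into the (2R,3R) bromo diol F7.
 - n-BuLi (3.3 equiv, THF, −78 °C) followed by DMF installs the formyl group and gives 9.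

- **Step 4.** The doubly deprotonated ketone 3 may enolise too little, so the condensation is slow and flavanone formation or Cannizzaro loss of 9 takes over.
 - Fallback, from 3 back to 11: lower the charge on ring A.
 - Allyl bromide and K2CO3 in acetone alkylate only the free 4-OH of 3 to give the allyl ether F8; the chelated 2-OH stays.
 - F8 condenses with 9 under Ba(OH)2·8H2O in MeOH through the aldol adduct F9 to the O-allyl chalcone F10.
 - Pd(PPh3)4 (2 mol %) with morpholine in THF at rt removes the allyl group under neutral conditions to give 11.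

**Further compounds**
F1 | step 3 | racemic threo 3-[(3,3-dimethyloxiran-2-yl)(hydroxy)methyl]-4-hydroxybenzaldehyde (1:1 of 8 and its mirror image) | O=Cc1ccc(O)c(c1)[C@@H](O)[C@@H]1OC1(C)C.O=Cc1ccc(O)c(c1)[C@H](O)[C@H]1OC1(C)C
F2 | step 3 | racemic trans 3-hydroxy-2-(2-hydroxypropan-2-yl)-2,3-dihydro-1-benzofuran-5-carbaldehyde (1:1 of 9 and its mirror image) | O=Cc1ccc2c(c1)[C@@H](O)[C@H](C(C)(C)O)O2.O=Cc1ccc2c(c1)[C@H](O)[C@@H](C(C)(C)O)O2
F3 | step 3 | (2S,3S)-5-formyl-2-(2-hydroxypropan-2-yl)-2,3-dihydro-1-benzofuran-3-yl 2-methylpropanoate | O=Cc1ccc2c(c1)[C@H](OC(=O)C(C)C)[C@@H](C(C)(C)O)O2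
F4 | step 2 | 5-bromosalicylaldehyde (5-bromo-2-hydroxybenzaldehyde) | O=Cc1cc(Br)ccc1O
F5 | step 2 | racemic 4-bromo-2-(1-hydroxy-3-methylbut-2-en-1-yl)phenol | CC(C)=CC(O)c1cc(Br)ccc1O
F6 | step 2 | 4-bromo-2-{(R)-[(2S)-3,3-dimethyloxiran-2-yl](hydroxy)methyl}phenol | Brc1ccc(O)c(c1)[C@@H](O)[C@@H]1OC1(C)C
F7 | step 2 | (2R,3R)-5-bromo-2-(2-hydroxypropan-2-yl)-2,3-dihydro-1-benzofuran-3-ol | Brc1ccc2c(c1)[C@@H](O)[C@H](C(C)(C)O)O2
F8 | step 4 | 1-[2-hydroxy-3-(3-methylbut-2-en-1-yl)-4-(prop-2-en-1-yloxy)phenyl]ethan-1-one | CC(=O)c1ccc(OCC=C)c(CC=C(C)C)c1O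
F9 | step 4 | aldol adduct of F8 and 9 (both carbinol epimers) | CC(C)=CCc1c(OCC=C)ccc(C(=O)CC(O)c2ccc3c(c2)[C@@H](O)[C@H](C(C)(C)O)O3)c1O
F10 | step 4 | 4'-O-allyl paratocarpin G | CC(C)=CCc1c(OCC=C)ccc(C(=O)/C=C/c2ccc3c(c2)[C@@H](O)[C@H](C(C)(C)O)O3)c1O
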